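**Remarks.** C1–C10 in the text are daucane locants: C1 = methyl-bearing ring-fusion carbon, C2, C3, C4 = isopropyl carbinol, C5 = ring-fusion CH, C6 = acyloxy carbon, C7, C8 = methyl carbinol, C9=C10. The target is (1R,4R,5S,6S,8S). Bicyclic intermediates are named with the azulene locants of the target.
Assumption: compounds 1, 3 and 19 are commercial; no bond to the stereocentre of (S)-citramalic acid is broken, so it becomes C8 (S) of the target.

## The problem

The target is a trans-fused bicyclo[5.3.0]decane (five-membered ring C1–C5, seven-membered ring C1, C5–C10) with a vanillate on its only secondary alcohol. The quaternary C1 sits at the ring fusion next to the cis C9=C10 alkene, so it must be set early and in a fixed relation to C5 (CH3 β, H-5 α). C5 is the hub of the contiguous array C1–C5(–C4)–C6; once C1 and the trans fusion exist, C4 and C6 can be controlled from the ring. C8, a tertiary allylic carbinol 1,4 to C1 across the alkene, is too remote for that and is best brought in as a stereocentre of its own. Sensitive points are the tertiary allylic alcohol at C8 (ionisation, 1,3-shift), every β-oxygenated ketone on the way (retro-aldol, β-elimination, epimerisation at C5) and the phenolic aryl ester (base). The feature the plan uses: read C9 as a ketone (it becomes C9=C10 through its enol triflate) and C5–C6 as an alkene (it becomes H-5/O-6 by hydroboration). The seven-membered ring is then a cyclohept-4-enone C9(=O)–C10–C1–C5=C6–C7–C8, with the carbonyl flanked by the fully substituted C8 and with C1 part of the cyclopentane. That is the product pattern of the Claisen ring expansion of a 2-methylene-tetrahydrofuran (ring O–C9–C8–C7–C6) bearing a cyclopentenyl group (C5=C1) on C6: C8 rides through as a ring atom of the ether, and C1 is created as the terminus of the [3,3] shift.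

## Retrosynthesis

**23 ⇒ 22 ⇒ 18 + 21.** The C6–O acyl bond is cut last. C6–OH is the only secondary hydroxyl of 18 (C4–OH is tertiary, C8–O is silylated), so no differentiation is needed. The phenol is carried as a silyl ether so that one fluoride step frees both it and C8–OH. The forward step must acylate a hindered alcohol without touching C6's configuration.

**18 ⇒ 17 ⇒ 16.** The C4–isopropyl bond is cut to the trans-fused cyclopentanone 17, masked as the ketal 16. Adding isopropyl after the ring fusion is set (rather than before) gives the nucleophile a clear face: anti to the C5–C6 bond beside the carbonyl and anti to the angular methyl.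

**16 ⇒ 15 ⇒ 14 ⇒ 13.** No skeletal bond is cut. C9=C10 goes back to the enol triflate 14 of ketone 13, which can enolise only towards C10. H-5/6-OH go back to the C5=C6 alkene. Running the hydroboration on the triflate 14 (not on the diene) keeps the second alkene electron-poor and inert. Asked of the forward reactions: borane on the α-face of C5=C6.

**13 ⇒ 12 (key).** The C1–C10 bond is cut and the C6–O bond re-formed: the cycloheptenone becomes the 2-methylene-tetrahydrofuran 12. This single cut removes the seven-membered ring and the quaternary centre; 12 has only two stereocentres (C6, C8), each set independently. A cut at C9=C10 (metathesis) would leave the quaternary centre still to be made. Asked of the forward reaction: a [3,3] shift onto a fully substituted cyclopentene carbon, with chirality transfer from C6 to C1.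

**12 ⇒ 11 ⇒ 10 ⇒ 8.** The exocyclic methylene (C10) comes from the lactone carbonyl of 11 by titanium methylenation. Lactone 10 comes from ketone 8 by enantioselective reduction at C6 and acyl transfer from the dioxolanone (via 9).

**8 ⇒ 4 + 2.** The C5–C6 bond is cut between an acyl unit and an alkenyl metal (via 5, 6 and 7). Acid 4 is the acetonide of 3, which supplies C6–C9 and the C8 stereocentre. Bromo-ketal 2 comes from 1 and supplies the cyclopentane with the C1 methyl and the masked C4 ketone.

## Roads not taken

**Alternative 1:** (the obvious one) Cut C9=C10 by ring-closing metathesis and C5–C6 by an aldol. Forward: conjugate addition of a vinyl metal to a 3-methylcyclopentenone, trapping of the enolate with a chiral β-silyloxy aldehyde, isopropyl addition, then metathesis of diene A1. Each bond and each stereocentre needs its own step. The enolate is trapped next to a quaternary carbon whose two substituents (methyl, vinyl) are nearly equal in size, so the trans fusion is not secured without a bulky vinyl surrogate that must later be removed. The acyclic aldehyde with the C8 quaternary carbinol needs a synthesis of its own. The metathesis joins two vinyl groups that both sit on fully substituted carbons. The chosen plan makes ring, quaternary centre and two functional handles in one step.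

**Alternative 2:** Cut C5–C1/C5–C10 and C7–C8 by a formal [4+3]: rhodium-carbenoid cyclopropanation of the diene in the acyclic diazo ketone A2, then divinylcyclopropane rearrangement. The precursor is acyclic, which is attractive. But the methyl on the third cyclopropane carbon points into the boat transition state, and the enantioselectivity would rest on a chiral catalyst with an untried all-carbon ketone tether. The product has C5 as sp2 carbon and C4 as ketone with two nearly equivalent faces, so C4, C5, C6 and C8 would all remain to be set. The chosen plan takes its chirality from the pool and a reliable reduction and passes it on by a sigmatropic shift.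

**Alternative 3:** Cut C1–C5 by a dianionic Ireland–Claisen rearrangement of an (E)-allylic β-hydroxy ester (carbinol from asymmetric hydrogenation), giving the acid A3 with C1 and C5 set through a chair transition state. This is stereochemically safe for C1/C5, but no ring is formed. The C4 carbinol must be oxidised and rebuilt by a Barbier closure on a β-keto ester whose C5 is labile, and C6 and C8 would have to be set on an open chain before the seven-membered ring is closed. The chosen plan is shorter after its key step and sets C6 and C4 on the rigid bicycle.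

Key step: step 7

## Steps

Step 1
Reactants: 1 2-bromo-3-methylcyclopent-2-en-1-one
Product: 2 6-bromo-7-methyl-1,4-dioxaspiro[4.4]non-6-ene
Conditions: ethylene glycol, p-TsOH (cat.), benzene, reflux (Dean–Stark)
Reagents that add atoms: ethylene glycol, OCCO
Why: Acid-catalysed ketalisation; the α-bromo enone is the standard precursor of an α-keto-vinyl anion equivalent, and the bromine disfavours migration of the double bond.

Step 2
Reactants: 3 (S)-citramalic acid
Product: 4 2-[(4S)-2,2,4-trimethyl-5-oxo-1,3-dioxolan-4-yl]acetic acid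
Conditions: 2,2-dimethoxypropane, p-TsOH (cat.), rt
Reagents that add atoms: 2,2-dimethoxypropane, COC(C)(C)OC
Why: Acetonide formation of an α-hydroxy acid gives the five-membered dioxolanone selectively and leaves the β-carboxyl free; the stereocentre (later C8) is not touched.

Step 3
Reactants: 4 2-[(4S)-2,2,4-trimethyl-5-oxo-1,3-dioxolan-4-yl]acetic acid; 2 6-bromo-7-methyl-1,4-dioxaspiro[4.4]non-6-ene
Product: 8 (5S)-2,2,5-trimethyl-5-[2-(7-methyl-1,4-dioxaspiro[4.4]non-6-en-6-yl)-2-oxoethyl]-1,3-dioxolan-4-one, via acid chloride 5 (not isolated), via alkenyllithium 6 (not isolated), via alkenylzinc chloride 7 (not isolated)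
Conditions: 4, (COCl)2, DMF (cat.), CH2Cl2, then evaporation; 2, t-BuLi (2 equiv), THF, −78 °C, then ZnCl2; then 5, Pd(PPh3)4 (cat.), THF, 0 °C → rt
Reagents that add atoms: none
Why: Negishi acylation: bromine–lithium exchange gives the alkenyllithium, zinc lowers its basicity, and palladium couples it with the acid chloride without attack on the dioxolanone; this forms the C5–C6 bond.

Step 4
Reactants: 8 (5S)-2,2,5-trimethyl-5-[2-(7-methyl-1,4-dioxaspiro[4.4]non-6-en-6-yl)-2-oxoethyl]-1,3-dioxolan-4-one
Product: 10 (3S,5S)-3-hydroxy-3-methyl-5-(7-methyl-1,4-dioxaspiro[4.4]non-6-en-6-yl)oxolan-2-one, via hydroxy dioxolanone 9 (not isolated)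
Conditions: (R)-Me-CBS (cat.), BH3·SMe2, THF, −30 °C; MeOH; then DBU (cat.), CH2Cl2, rt
Reagents that add atoms: none
Why: Corey–Bakshi–Shibata reduction with the tetrasubstituted alkenyl group as the large and CH2 as the small substituent should give the (S)-carbinol at C6; under mild base this hydroxyl acylates itself on the activated dioxolanone carbonyl (5-exo-trig) with loss of acetone, giving the γ-lactone with C8–OH and the cyclopentenyl group cis.

Step 5
Reactants: 10 (3S,5S)-3-hydroxy-3-methyl-5-(7-methyl-1,4-dioxaspiro[4.4]non-6-en-6-yl)oxolan-2-one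
Product: 11 (3S,5S)-3-methyl-5-(7-methyl-1,4-dioxaspiro[4.4]non-6-en-6-yl)-3-[(triethylsilyl)oxy]oxolan-2-one
Conditions: Et3SiCl, imidazole, DMAP (cat.), DMF, 50 °C
Reagents that add atoms: chlorotriethylsilane, CC[Si](Cl)(CC)CC
Why: Silylation of the tertiary α-hydroxyl (the silyl triflate is avoided because it can open the dioxolane); the ether later prevents α-ketol rearrangement when the C9 ketone is enolised and shields the tertiary allylic alcohol from acid.

Step 6
Reactants: 11 (3S,5S)-3-methyl-5-(7-methyl-1,4-dioxaspiro[4.4]non-6-en-6-yl)-3-[(triethylsilyl)oxy]oxolan-2-one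
Product: 12 triethyl{[(3S,5S)-3-methyl-2-methylidene-5-(7-methyl-1,4-dioxaspiro[4.4]non-6-en-6-yl)oxolan-3-yl]oxy}silane
Conditions: Cp2TiMe2, toluene, 70 °C, dark; filtration through basic alumina
Reagents that add atoms: dimethyltitanocene, [CH3-].[CH3-].[Ti+4].[cH-]1cccc1.[cH-]1cccc1
Why: Petasis methylenation of a lactone carbonyl under non-acidic conditions gives the exocyclic enol ether (C10 is the new CH2) and leaves ketal, silyl ether and both stereocentres untouched.

Step 7
Reactants: 12 triethyl{[(3S,5S)-3-methyl-2-methylidene-5-(7-methyl-1,4-dioxaspiro[4.4]non-6-en-6-yl)oxolan-3-yl]oxy}silane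
Product: 13 (6'S,8a'R)-6',8a'-dimethyl-6'-[(triethylsilyl)oxy]-1',2',5',6',8',8a'-hexahydro-7'H-spiro[1,3-dioxolane-2,3'-azulen]-7'-one
Conditions: toluene, Et3N (trace), base-washed sealed tube, 185 °C
Reagents that add atoms: none
Why: Concerted [3,3] shift of the allyl vinyl ether C10=C9–O–C6–C5=C1: the C10–C1 bond forms, the C6–O bond breaks, C9 becomes the ketone and C5=C6 the new alkene. The closest known reaction type is the Claisen ring expansion of 2-methylene-5-alkenyl-tetrahydrofurans to cyclohept-4-enones and of 2-methylene-6-cycloalkenyl-tetrahydropyrans to fused cyclooctenones, including cases that create an angular methyl centre. The seven-membered carbocycle is closed by oxygen-to-carbon ring expansion: the ring O–C9–C8–C7–C6 loses O and gains C10, C1 and C5, through a chair-like six-membered array bridged by C7–C8. The bridge allows only one arrangement, the one that gives the cis ring alkene C5=C6. The new stereocentre C1 is controlled by C6: C10 is delivered to the cyclopentene face from which the C6–O bond departs, so (6S) gives (1R). C8 is a spectator, and because its oxygen is cis to the cyclopentenyl group in 12 it ends up cis to the C1 methyl in 13, as the target requires. Regioselectivity is not an issue (one allyl vinyl ether unit). The selectivity the step needs is rearrangement over acid-catalysed migration of the exocyclic double bond into the ring, secured by the base-washed vessel and trace amine.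

Step 8
Reactants: 13 (6'S,8a'R)-6',8a'-dimethyl-6'-[(triethylsilyl)oxy]-1',2',5',6',8',8a'-hexahydro-7'H-spiro[1,3-dioxolane-2,3'-azulen]-7'-one
Product: 14 (6'S,8a'R)-6',8a'-dimethyl-6'-[(triethylsilyl)oxy]-1',2',5',6'-tetrahydro-8a'H-spiro[1,3-dioxolane-2,3'-azulen]-7'-yl trifluoromethanesulfonate
Conditions: KHMDS, THF, −78 °C; PhNTf2, −78 → 0 °C
Reagents that add atoms: N-phenylbis(trifluoromethanesulfonimide), O=S(=O)(N(c1ccccc1)S(=O)(=O)C(F)(F)F)C(F)(F)F
Why: Enol triflate formation; the ketone can enolise only towards C10 because C8 is fully substituted, so a single C9=C10 enol triflate forms.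

Step 9
Reactants: 14 (6'S,8a'R)-6',8a'-dimethyl-6'-[(triethylsilyl)oxy]-1',2',5',6'-tetrahydro-8a'H-spiro[1,3-dioxolane-2,3'-azulen]-7'-yl trifluoromethanesulfonate
Product: 15 (3a'S,4'S,6'S,8a'R)-4'-hydroxy-6',8a'-dimethyl-6'-[(triethylsilyl)oxy]-1',2',3a',4',5',6'-hexahydro-8a'H-spiro[1,3-dioxolane-2,3'-azulen]-7'-yl trifluoromethanesulfonate
Conditions: BH3·THF, THF, 0 °C → rt; then NaBO3·4H2O, H2O, rt
Reagents that add atoms: sodium perborate, [Na+].[Na+].O[B-]1(O)OO[B-](O)(O)OO1
Why: Hydroboration–oxidation (syn, anti-Markovnikov): boron goes to the less substituted C6 and hydrogen to C5, while the electron-poor enol triflate alkene is left alone; borane should approach the α-face, anti to the angular C1 methyl that lies over C5 (as with Δ5-steroids) and anti to the β C8 silyloxy group, which sets H-5 α (trans fusion) and 6α-OH together.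

Step 10
Reactants: 15 (3a'S,4'S,6'S,8a'R)-4'-hydroxy-6',8a'-dimethyl-6'-[(triethylsilyl)oxy]-1',2',3a',4',5',6'-hexahydro-8a'H-spiro[1,3-dioxolane-2,3'-azulen]-7'-yl trifluoromethanesulfonate
Product: 16 (3a'S,4'S,6'S,8a'R)-6',8a'-dimethyl-6'-[(triethylsilyl)oxy]-1',2',3a',4',5',6'-hexahydro-8a'H-spiro[1,3-dioxolane-2,3'-azulen]-4'-ol
Conditions: Pd(OAc)2 (cat.), PPh3, HCO2H, Et3N, DMF, 60 °C
Reagents that add atoms: none
Why: Palladium-catalysed formate reduction of an enol triflate replaces OTf by H without moving the double bond and gives the cis C9=C10 alkene of the target.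

Step 11
Reactants: 16 (3a'S,4'S,6'S,8a'R)-6',8a'-dimethyl-6'-[(triethylsilyl)oxy]-1',2',3a',4',5',6'-hexahydro-8a'H-spiro[1,3-dioxolane-2,3'-azulen]-4'-ol
Product: 17 (3aS,4S,6S,8aR)-4-hydroxy-6,8a-dimethyl-6-[(triethylsilyl)oxy]-1,2,3a,4,5,6-hexahydroazulen-3(8aH)-one
Conditions: PPTS, acetone–H2O (10:1), 45 °C
Reagents that add atoms: water, O
Why: Mild acid hydrolysis of the dioxolane; the buffered acid should neither epimerise C5, dehydrate the β-hydroxy ketone nor ionise the tertiary allylic silyl ether.

Step 12
Reactants: 17 (3aS,4S,6S,8aR)-4-hydroxy-6,8a-dimethyl-6-[(triethylsilyl)oxy]-1,2,3a,4,5,6-hexahydroazulen-3(8aH)-one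
Product: 18 (3R,3aS,4S,6S,8aR)-6,8a-dimethyl-3-(propan-2-yl)-6-[(triethylsilyl)oxy]-1,2,3,3a,4,5,6,8a-octahydroazulene-3,4-diol
Conditions: i-PrMgCl (excess), CeCl3, THF, −78 → −20 °C
Reagents that add atoms: isopropylmagnesium chloride, CC(C)[Mg]Cl
Why: Organocerium 1,2-addition, chosen to suppress enolisation, β-hydride reduction and retro-aldol of the alkoxide; the nucleophile should enter from the α-face, anti to the β-oriented C5–C6 bond beside the carbonyl and to the angular methyl, giving 4β-OH and 4α-isopropyl.

Step 13
Reactants: 19 vanillic acid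
Product: 21 4-[(tert-butyldimethylsilyl)oxy]-3-methoxybenzoic acid, via bis-silyl derivative 20 (not isolated)
Conditions: TBSCl (2.2 equiv), imidazole, DMF, rt; then AcOH–H2O–THF, rt
Reagents that add atoms: tert-butyldimethylsilyl chloride, CC(C)(C)[Si](C)(C)Cl
Why: Silylation of phenol and acid, then selective hydrolysis of the much more labile silyl ester under mild aqueous acid, which the aryl silyl ether survives.

Step 14
Reactants: 18 (3R,3aS,4S,6S,8aR)-6,8a-dimethyl-3-(propan-2-yl)-6-[(triethylsilyl)oxy]-1,2,3,3a,4,5,6,8a-octahydroazulene-3,4-diol; 21 4-[(tert-butyldimethylsilyl)oxy]-3-methoxybenzoic acid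
Product: 22 (3R,3aS,4S,6S,8aR)-3-hydroxy-6,8a-dimethyl-3-(propan-2-yl)-6-[(triethylsilyl)oxy]-1,2,3,3a,4,5,6,8a-octahydroazulen-4-yl 4-[(tert-butyldimethylsilyl)oxy]-3-methoxybenzoate
Conditions: DCC, DMAP, CH2Cl2, rt → 40 °C
Reagents that add atoms: none
Why: Steglich esterification; only the secondary C6–OH is acylated (C4–OH is tertiary, C8–O silylated), and the C6–O bond is not broken, so its configuration is kept.

Step 15
Reactants: 22 (3R,3aS,4S,6S,8aR)-3-hydroxy-6,8a-dimethyl-3-(propan-2-yl)-6-[(triethylsilyl)oxy]-1,2,3,3a,4,5,6,8a-octahydroazulen-4-yl 4-[(tert-butyldimethylsilyl)oxy]-3-methoxybenzoate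
Product: 23 (3R,3aS,4S,6S,8aR)-3,6-dihydroxy-6,8a-dimethyl-3-(propan-2-yl)-1,2,3,3a,4,5,6,8a-octahydroazulen-4-yl 4-hydroxy-3-methoxybenzoate
Conditions: TBAF, AcOH, THF, 0 °C → rt
Reagents that add atoms: none
Why: Fluoride cleaves the aryl silyl ether and the tertiary triethylsilyl ether in one step; the acetic acid buffer should protect the aryl ester from the phenoxide/alkoxide and avoid strong acid at the tertiary allylic alcohol.

## Compound list

1 | 2-bromo-3-methylcyclopent-2-en-1-one | CC1=C(Br)C(=O)CC1 | starting material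
2 | 6-bromo-7-methyl-1,4-dioxaspiro[4.4]non-6-ene | CC1=C(Br)C2(CC1)OCCO2 | intermediate
3 | (S)-citramalic acid, (2S)-2-hydroxy-2-methylbutanedioic acid | C[C@](O)(CC(=O)O)C(=O)O | starting material
4 | 2-[(4S)-2,2,4-trimethyl-5-oxo-1,3-dioxolan-4-yl]acetic acid | C[C@@]1(CC(=O)O)OC(C)(C)OC1=O | intermediate
5 | 2-[(4S)-2,2,4-trimethyl-5-oxo-1,3-dioxolan-4-yl]acetyl chloride | C[C@@]1(CC(=O)Cl)OC(C)(C)OC1=O | intermediate
6 | (7-methyl-1,4-dioxaspiro[4.4]non-6-en-6-yl)lithium | [Li]C1=C(C)CCC12OCCO2 | intermediate
7 | chloro(7-methyl-1,4-dioxaspiro[4.4]non-6-en-6-yl)zinc | Cl[Zn]C1=C(C)CCC12OCCO2 | intermediate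
8 | (5S)-2,2,5-trimethyl-5-[2-(7-methyl-1,4-dioxaspiro[4.4]non-6-en-6-yl)-2-oxoethyl]-1,3-dioxolan-4-one | C[C@@]1(CC(=O)C2=C(C)CCC23OCCO3)OC(C)(C)OC1=O | intermediate
9 | (5S)-5-[(2S)-2-hydroxy-2-(7-methyl-1,4-dioxaspiro[4.4]non-6-en-6-yl)ethyl]-2,2,5-trimethyl-1,3-dioxolan-4-one | C[C@@]1(C[C@H](O)C2=C(C)CCC23OCCO3)OC(C)(C)OC1=O | intermediate
10 | (3S,5S)-3-hydroxy-3-methyl-5-(7-methyl-1,4-dioxaspiro[4.4]non-6-en-6-yl)oxolan-2-one | C[C@]1(O)C[C@@H](C2=C(C)CCC23OCCO3)OC1=O | intermediate
11 | (3S,5S)-3-methyl-5-(7-methyl-1,4-dioxaspiro[4.4]non-6-en-6-yl)-3-[(triethylsilyl)oxy]oxolan-2-one | C[C@]1(O[Si](CC)(CC)CC)C[C@@H](C2=C(C)CCC23OCCO3)OC1=O | intermediate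
12 | triethyl{[(3S,5S)-3-methyl-2-methylidene-5-(7-methyl-1,4-dioxaspiro[4.4]non-6-en-6-yl)oxolan-3-yl]oxy}silane | C[C@]1(O[Si](CC)(CC)CC)C[C@@H](C2=C(C)CCC23OCCO3)OC1=C | intermediate
13 | (6'S,8a'R)-6',8a'-dimethyl-6'-[(triethylsilyl)oxy]-1',2',5',6',8',8a'-hexahydro-7'H-spiro[1,3-dioxolane-2,3'-azulen]-7'-one (C9 ketone, C5=C6 alkene, C4 ketal) | O=C1C[C@@]2(C)CCC3(OCCO3)C2=CC[C@]1(C)O[Si](CC)(CC)CC | intermediate
14 | (6'S,8a'R)-6',8a'-dimethyl-6'-[(triethylsilyl)oxy]-1',2',5',6'-tetrahydro-8a'H-spiro[1,3-dioxolane-2,3'-azulen]-7'-yl trifluoromethanesulfonate | FC(F)(F)S(=O)(=O)OC1=C[C@@]2(C)CCC3(OCCO3)C2=CC[C@]1(C)O[Si](CC)(CC)CC | intermediate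
15 | (3a'S,4'S,6'S,8a'R)-4'-hydroxy-6',8a'-dimethyl-6'-[(triethylsilyl)oxy]-1',2',3a',4',5',6'-hexahydro-8a'H-spiro[1,3-dioxolane-2,3'-azulen]-7'-yl trifluoromethanesulfonate | O[C@H]2C[C@](C)(O[Si](CC)(CC)CC)C(OS(=O)(=O)C(F)(F)F)=C[C@@]3(C)CCC4(OCCO4)[C@H]23 | intermediate
16 | (3a'S,4'S,6'S,8a'R)-6',8a'-dimethyl-6'-[(triethylsilyl)oxy]-1',2',3a',4',5',6'-hexahydro-8a'H-spiro[1,3-dioxolane-2,3'-azulen]-4'-ol | O[C@H]2C[C@](C)(O[Si](CC)(CC)CC)C=C[C@@]3(C)CCC4(OCCO4)[C@H]23 | intermediate
17 | (3aS,4S,6S,8aR)-4-hydroxy-6,8a-dimethyl-6-[(triethylsilyl)oxy]-1,2,3a,4,5,6-hexahydroazulen-3(8aH)-one | O[C@H]2C[C@](C)(O[Si](CC)(CC)CC)C=C[C@@]3(C)CCC(=O)[C@H]23 | intermediate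
18 | (3R,3aS,4S,6S,8aR)-6,8a-dimethyl-3-(propan-2-yl)-6-[(triethylsilyl)oxy]-1,2,3,3a,4,5,6,8a-octahydroazulene-3,4-diol | O[C@H]2C[C@](C)(O[Si](CC)(CC)CC)C=C[C@@]3(C)CC[C@@](O)(C(C)C)[C@H]23 | intermediate
19 | vanillic acid, 4-hydroxy-3-methoxybenzoic acid | COc1cc(C(=O)O)ccc1O | starting material
20 | tert-butyldimethylsilyl 4-[(tert-butyldimethylsilyl)oxy]-3-methoxybenzoate | COc1cc(C(=O)O[Si](C)(C)C(C)(C)C)ccc1O[Si](C)(C)C(C)(C)C | intermediate
21 | 4-[(tert-butyldimethylsilyl)oxy]-3-methoxybenzoic acid | COc1cc(C(=O)O)ccc1O[Si](C)(C)C(C)(C)C | intermediate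
22 | (3R,3aS,4S,6S,8aR)-3-hydroxy-6,8a-dimethyl-3-(propan-2-yl)-6-[(triethylsilyl)oxy]-1,2,3,3a,4,5,6,8a-octahydroazulen-4-yl 4-[(tert-butyldimethylsilyl)oxy]-3-methoxybenzoate | COc1cc(C(=O)O[C@H]2C[C@](C)(O[Si](CC)(CC)CC)C=C[C@@]3(C)CC[C@@](O)(C(C)C)[C@H]23)ccc1O[Si](C)(C)C(C)(C)C | intermediate
23 | (3R,3aS,4S,6S,8aR)-3,6-dihydroxy-6,8a-dimethyl-3-(propan-2-yl)-1,2,3,3a,4,5,6,8a-octahydroazulen-4-yl 4-hydroxy-3-methoxybenzoate | COc1cc(C(=O)O[C@H]2C[C@](C)(O)C=C[C@@]3(C)CC[C@@](O)(C(C)C)[C@H]23)ccc1O | target

## Step count and least certain steps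

Total: 15 steps. Longest linear sequence: 13 steps (3 → 4 → 8 → 10 → 11 → 12 → 13 → 14 → 15 → 16 → 17 → 18 → 22 → 23); steps 1 and 13 are side branches.

**Step 7 (key step).** Most likely failure: the exocyclic enol ether isomerises to the endocyclic dihydrofuran (traces of acid or titanium residues), which cannot rearrange. The shift may also be slow, because the new bond is made to a fully substituted cyclopentene carbon and the C1 methyl is pushed towards the C8 silyloxy group; at the temperature then needed, C6–O cleavage with elimination could compete.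

**Step 9.** Most likely failure: poor facial selectivity. The C1 methyl (β) and the C10 arm of the seven-membered ring (α) flank C5 at similar distances, so attack syn to the methyl would give the cis-fused 6β-alcohol. Addition to this hindered trisubstituted alkene may also be slow enough for borane to begin reducing the triflate.
Fallback, from 14 back to 15: dimethyldioxirane (acetone, 0 °C) epoxidises only the electron-rich C5=C6 bond, from the α-face, to the epoxide F1. Titanocene(III) chloride (Cp2TiCl2, Zn, 1,4-cyclohexadiene, THF) then cleaves the C5–O bond homolytically, and hydrogen-atom transfer to the planar ring-fusion radical from the side away from the angular methyl gives 15. C5 is then set by radical reduction and no longer by the face of attack on the alkene.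

**Step 4.** Most likely failure: low enantioselectivity or slow reduction, because both groups on the ketone are bulky (a tetrasubstituted alkenyl with an ortho-like ketal, and a CH2 next to a quaternary carbon); incomplete acyl transfer is a lesser risk.

**Step 12.** Most likely failure: enolisation or β-hydride reduction of the hindered ketone by the secondary Grignard reagent, or retro-aldol opening of the seven-membered ring through the C6 alkoxide.
Fallback, from 17 back to 18: isopropenylmagnesium bromide/CeCl3 (no β-hydrogen, smaller) gives the isopropenyl carbinol F2. Hydrogen-atom-transfer hydrogenation (Mn(dpm)3, PhSiH3, t-BuOOH, i-PrOH) then reduces only the 1,1-disubstituted alkene, since the hindered cis C9=C10 alkene would give a less stable secondary radical, and gives 18.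

## Further compounds

F1 | step 9 | 5α,6α-epoxide of 14 (daucane locants; epoxide oxygen on the face opposite the C1 methyl) | O1[C@H]2C[C@](C)(O[Si](CC)(CC)CC)C(OS(=O)(=O)C(F)(F)F)=C[C@@]3(C)CCC4(OCCO4)[C@]123
F2 | step 12 | 4-isopropenyl analogue of 18: 6,8a-dimethyl-3-(prop-1-en-2-yl)-6-[(triethylsilyl)oxy]-1,2,3,3a,4,5,6,8a-octahydroazulene-3,4-diol, same configuration as 18 | O[C@H]2C[C@](C)(O[Si](CC)(CC)CC)C=C[C@@]3(C)CC[C@@](O)(C(C)=C)[C@H]23
A1 | alternative 1 | metathesis precursor: 2-(1,3-dihydroxy-3-methylpent-4-enyl)-1-isopropyl-3-methyl-3-vinylcyclopentan-1-ol with the target configuration at C1, C4, C5, C6 and C8 | C=C[C@@](C)(O)C[C@H](O)[C@H]1[C@](O)(C(C)C)CC[C@]1(C)C=C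
A2 | alternative 2 | (7E,9E)-10-[(tert-butyldimethylsilyl)oxy]-3-diazo-7-methyldeca-1,7,9-trien-4-one | C=CC(=[N+]=[N-])C(=O)CC/C(C)=C/C=C/O[Si](C)(C)C(C)(C)C
A3 | alternative 3 | (2R,3R)-2-[(3R)-6-chloro-3-methylhex-1-en-3-yl]-3-hydroxy-4-methylpentanoic acid | OC(=O)[C@@H]([C@H](O)C(C)C)[C@@](C)(C=C)CCCCl
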